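The vessel is closed, stirred and held at one temperature; you charge it with substrate and wait.

| flask | substrate | remark | time |
|---|---|---|---|
| dusk | 0.081 M | run made earlier |  |
| flask | 0.054 M |  | 3.0 d |

dusk run (percent of the substrate charged)

| time / h | substrate / % | side product / % | target / % |
|---|---|---|---|
| 4.00 | 98.2 | 0.6 | 0 |
| 8.00 | 93.9 | 2.4 | 1.8 |
| 12.0 | 86.8 | 8.8 | 3.6 |
| 15.0 | 82.3 | 12.2 | 3.7 |
| 20.0 | 69.1 | 20.7 | 6.5 |

(readings scatter by 1 percentage point)

- percentages count the substrate that a species holds: one side product counts as two

- the largest share of what was charged as substrate, at 3.0 d belongs to (substrate / side product / target)
- the largest share itself, whichever of these holds it, in percent of the substrate charged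

The dusk run opens with a lag, the induction period: at 4.00 h the substrate has lost 1.8 percentage points, close to the scatter. Later the loss climbs. On logarithms, from 8.00 h to 20.0 h, its slope against time reads 1.77, near 2. I read that as a slow step seeding a faster one, and I assume the faster step is bimolecular, which one run cannot test.

So the flask at 3.0 d reads 8.64 on a clock, [substrate] as charged times the square of the time, with the last dusk reading as unit. In logarithms, the smaller charge takes off 0.176 and the longer time adds 1.11.

By the square law, stretched past the readings, my estimate puts the loss of half the substrate at clock 1.62, which for the flask is 1.30 d. At the end the same law would claim a loss of 267%, more than the whole charge, so the law must fail before then, and I expect little substrate in the flask. The split then matters: the last dusk reading shows more side product than target, 76.1% of the two together. If the flask, at its smaller charge, spent its substrate on that same split, which is my assumption and carries the scatter of the readings, side product would hold about that share.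

The forecast also says side product, at 75%, range 62% to 86%, “assuming a bimolecular step”; its share comes from its own integration.

    substrate + target → 2 target (k = 0.0558 /M/min)
    substrate → target (k = 3.99 × 10⁻⁵ /min)
    substrate → decomposition product (k = 3.23 × 10⁻⁶ /min)
    substrate + target → side product (k = 0.0477 /M/min)

The flask gives side product at 75.0%. Left to 30.0 d, the flask holds 82.8% side product. At 1.50 d the flask reads 2.16 on the clock, more than the 1.62 reckoned, and holds 49.3% substrate. A neighbour charged with 0.013 M reads 2.08 on the same clock at 3.00 d and holds 50.5% substrate.

(The data are simulated with made-up constants; noise was put on by code.)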